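**Retrosynthetic overview**
1. Last bond C6–C7: intramolecular Hosomi–Sakurai allylation of a butenolide allylsilane onto the C6 aldehyde closes the cyclohexane and turns the butenolide into the cis-fused α-methylene lactone.
2. C8–C9: catalytic asymmetric vinylogous Mukaiyama aldol joins the C10 aldehyde 25 (fragments A+B) with the C5 silyloxyfuran 18 (fragment C) at step 17 of 22; OH-directed epoxidation and methacrylation follow.
3. C5–C10 (quaternary methyl/vinyl centre next to the C5 methine): enantioselective boron-enolate Ireland–Claisen rearrangement of the ester made from C5 acid 5 (fragment A) and C5 allylic alcohol 10 (fragment B).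
4. Three C5 fragments of similar size, each made in 3–5 steps from feedstocks of at most seven non-hydrogen atoms (2-methylidenepropane-1,3-diol, but-2-yne-1,4-diol, furfural).
5. Ring order: butenolide (already in fragment C) → oxirane (step 18) → cyclohexane (step 22).

Locants in the Why lines are elemane-type labels of the target: C10 quaternary, C9 (O-methacrylate), C8 (lactone O), C7, C6 (OH), C5; C1–C2 oxirane; C4(=C3)–C15 acrolein; C11(=C13)–C12 lactone.

Assumption: the sense of induction of the (R,R)-diazaborolidine bromide (step 13) and of the (R,R)-(salen)CrSbF6 catalyst (step 17) is as stated; if either is reversed, its antipode is used.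

**Fragment A**

Step 1
Reactants: 1 2-methylidenepropane-1,3-diol
Product: 2 2-(hydroxymethyl)prop-2-en-1-yl 2,2-dimethylpropanoate
Conditions: pivaloyl chloride (0.9 equiv), pyridine, CH2Cl2, −20 °C
Reagents that add atoms: pivaloyl chloride CC(C)(C)C(Cl)=O
Why: Statistical mono-acylation of the symmetrical diol with a sub-stoichiometric amount of the bulky acyl chloride gives the mono-ester, and no stereocentre is formed.

Step 2
Reactants: 2 2-(hydroxymethyl)prop-2-en-1-yl 2,2-dimethylpropanoate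
Product: 3 2-(bromomethyl)prop-2-en-1-yl 2,2-dimethylpropanoate
Conditions: CBr4, PPh3, CH2Cl2, 0 °C
Reagents that add atoms: tetrabromomethane BrC(Br)(Br)Br
Why: Appel bromination converts the remaining allylic alcohol into the bromide under neutral conditions that leave the pivalate untouched.

Step 3
Reactants: 3 2-(bromomethyl)prop-2-en-1-yl 2,2-dimethylpropanoate
Product: 5 3-{[(2,2-dimethylpropanoyl)oxy]methyl}but-3-enoic acid, via allylzinc bromide 4 (not isolated)
Conditions: Zn dust, LiCl, THF, 0 °C; then CO2 (1 atm), DMF, 25 °C; 1 M HCl work-up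
Reagents that add atoms: carbon dioxide O=C=O
Why: Zinc insertion into the allylic bromide and carboxylation of the allylzinc (both allyl termini are equivalent) give the β,γ-unsaturated acid without moving the double bond into conjugation.

**Fragment B**

Step 4
Reactants: 6 but-2-yne-1,4-diol
Product: 7 4-[(triethylsilyl)oxy]but-2-yn-1-ol
Conditions: NaH (1.0 equiv), THF, 0 °C; Et3SiCl (1.0 equiv)
Reagents that add atoms: chlorotriethylsilane CC[Si](Cl)(CC)CC
Why: Silylation of the sparingly soluble monosodium alkoxide mono-protects the symmetrical diol.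

Step 5
Reactants: 7 4-[(triethylsilyl)oxy]but-2-yn-1-ol
Product: 9 (2Z)-3-iodo-4-[(triethylsilyl)oxy]but-2-en-1-ol, via cyclic alkenylalanate 8 (not isolated)
Conditions: NaAlH2(OCH2CH2OMe)2 (1.5 equiv), Et2O, 0 °C; then I2, −78 → 0 °C
Reagents that add atoms: iodine [I][I]
Why: Hydroxyl-directed trans-hydroalumination puts aluminium on the distal alkyne carbon in a five-membered alanate, and iodinolysis with retention fixes the (Z)-iodoalkene geometry.

Step 6
Reactants: 9 (2Z)-3-iodo-4-[(triethylsilyl)oxy]but-2-en-1-ol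
Product: 10 (2E)-3-methyl-4-[(triethylsilyl)oxy]but-2-en-1-ol
Conditions: Me2CuLi (3 equiv), Et2O, −30 → 0 °C; NH4Cl work-up
Reagents that add atoms: lithium dimethylcuprate [Li+].C[Cu-]C
Why: Cuprate cross-coupling replaces iodine by methyl with retention, so the methyl group ends cis to the hydroxymethyl group, which is the alkene geometry the Claisen step needs.

**Fragment C**

Step 7
Reactants: 11 furan-2-carbaldehyde
Product: 14 furan-2(5H)-one, via furan-2-yl formate 12 (not isolated), via furan-2(3H)-one 13 (not isolated)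
Conditions: 30% H2O2, HCO2H, CH2Cl2, reflux (performic acid formed in the flask); then Et3N (cat.), 25 °C
Reagents that add atoms: hydrogen peroxide OO
Why: Baeyer–Villiger oxidation of the aldehyde, hydrolysis of the formate and base isomerisation of the β,γ-unsaturated lactone give the conjugated butenolide.

Step 8
Reactants: 14 furan-2(5H)-one
Product: 15 trans-3,4-dibromodihydrofuran-2(3H)-one (racemate)
Conditions: Br2, CH2Cl2, 25 °C
Reagents that add atoms: bromine BrBr
Why: Electrophilic anti addition of bromine to the enoate double bond gives the trans dibromide, whose configuration is lost in the next step.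

Step 9
Reactants: 15 trans-3,4-dibromodihydrofuran-2(3H)-one
Product: 16 3-bromofuran-2(5H)-one
Conditions: Et3N, Et2O, 0 °C
Reagents that add atoms: none
Why: E1cB dehydrobromination removes the acidic α-hydrogen and the β-bromide and leaves the α-bromobutenolide.

Step 10
Reactants: 16 3-bromofuran-2(5H)-one
Product: 17 3-[(trimethylsilyl)methyl]furan-2(5H)-one
Conditions: Me3SiCH2MgCl, ZnCl2, THF, 0 °C (gives Me3SiCH2ZnCl); then 16, Pd(PPh3)4 (3 mol%), THF, 45 °C
Reagents that add atoms: (trimethylsilyl)methylmagnesium chloride C[Si](C)(C)C[Mg]Cl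
Why: Negishi coupling of the α-bromo enoate with an alkylzinc that has no β-hydrogen installs the silylmethyl group and so creates the 2-carbonyl allylsilane.

Step 11
Reactants: 17 3-[(trimethylsilyl)methyl]furan-2(5H)-one
Product: 18 trimethyl({3-[(trimethylsilyl)methyl]furan-2-yl}oxy)silane
Conditions: Me3SiOTf, Et3N, Et2O, 0 °C; filtration, distillation
Reagents that add atoms: trimethylsilyl trifluoromethanesulfonate C[Si](C)(C)OS(=O)(=O)C(F)(F)F
Why: Soft enolisation at the γ-position and O-silylation give the aromatic 2-silyloxyfuran, the dienol ether for the vinylogous aldol.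

**Union of A and B, main line**

Step 12
Reactants: 5 3-{[(2,2-dimethylpropanoyl)oxy]methyl}but-3-enoic acid; 10 (2E)-3-methyl-4-[(triethylsilyl)oxy]but-2-en-1-ol
Product: 19 (2E)-3-methyl-4-[(triethylsilyl)oxy]but-2-en-1-yl 3-{[(2,2-dimethylpropanoyl)oxy]methyl}but-3-enoate
Conditions: DCC, DMAP (5 mol%), CH2Cl2, 0 °C
Reagents that add atoms: none
Why: Steglich esterification joins fragments A and B, and low temperature with little DMAP keeps the β,γ-unsaturated acyl group from conjugating.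

Step 13
Reactants: 19 (2E)-3-methyl-4-[(triethylsilyl)oxy]but-2-en-1-yl 3-{[(2,2-dimethylpropanoyl)oxy]methyl}but-3-enoate
Product: 21 (2S,3S)-2-{3-[(2,2-dimethylpropanoyl)oxy]prop-1-en-2-yl}-3-methyl-3-{[(triethylsilyl)oxy]methyl}pent-4-enoic acid, via boron ketene acetal 20 (not isolated)
Conditions: (4R,5R)-2-bromo-4,5-diphenyl-1,3-bis{[3,5-bis(trifluoromethyl)phenyl]sulfonyl}-1,3,2-diazaborolidine (1.2 equiv), Et3N, toluene–hexane, −78 °C; then −20 → 4 °C, 48 h; aqueous work-up
Reagents that add atoms: none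
Why: Enantioselective Ireland–Claisen rearrangement in which Et3N in toluene–hexane gives the E(O) boron enolate and a chair transition state with the (E)-allyl unit forms the C5–C10 bond, so the quaternary methyl/vinyl centre C10 and the adjacent C5 are set together with the chiral diazaborolidine fixing the absolute sense.

Step 14
Reactants: 21 (2S,3S)-2-{3-[(2,2-dimethylpropanoyl)oxy]prop-1-en-2-yl}-3-methyl-3-{[(triethylsilyl)oxy]methyl}pent-4-enoic acid
Product: 22 (2S,3S)-2-(3-hydroxyprop-1-en-2-yl)-3-methyl-3-{[(triethylsilyl)oxy]methyl}pent-4-en-1-ol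
Conditions: LiAlH4 (4 equiv), THF, 0 → 25 °C; Rochelle-salt work-up
Reagents that add atoms: none
Why: Hydride reduction converts the acid into the C6 primary alcohol and cleaves the pivalate in the same operation without touching the silyl ether or the stereocentres.

Step 15
Reactants: 22 (2S,3S)-2-(3-hydroxyprop-1-en-2-yl)-3-methyl-3-{[(triethylsilyl)oxy]methyl}pent-4-en-1-ol
Product: 23 triethyl{[(2S,3S)-2-ethenyl-3,4-bis{[(4-methoxybenzyl)oxy]methyl}-2-methylpent-4-en-1-yl]oxy}silane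
Conditions: NaH (2.5 equiv), 4-methoxybenzyl chloride (2.4 equiv), Bu4NI (cat.), DMF, 0 → 25 °C
Reagents that add atoms: 4-methoxybenzyl chloride COc1ccc(CCl)cc1
Why: Williamson etherification protects both primary hydroxyls as PMB ethers, which survive the Lewis acid, peroxide and acylation steps and are removed oxidatively later.

Step 16
Reactants: 23 triethyl{[(2S,3S)-2-ethenyl-3,4-bis{[(4-methoxybenzyl)oxy]methyl}-2-methylpent-4-en-1-yl]oxy}silane
Product: 25 (2S,3S)-2-ethenyl-3,4-bis{[(4-methoxybenzyl)oxy]methyl}-2-methylpent-4-enal, via primary alcohol 24 (not isolated)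
Conditions: IBX (3 equiv), DMSO, 25 °C
Reagents that add atoms: none
Why: IBX in DMSO cleaves the primary triethylsilyl ether and oxidises the freed neopentyl alcohol in the same flask to the non-enolisable α-quaternary aldehyde.

**Late coupling with fragment C and endgame**

Step 17
Reactants: 25 (2S,3S)-2-ethenyl-3,4-bis{[(4-methoxybenzyl)oxy]methyl}-2-methylpent-4-enal; 18 trimethyl({3-[(trimethylsilyl)methyl]furan-2-yl}oxy)silane
Product: 27 (5R)-5-[(1S,2S,3S)-2-ethenyl-1-hydroxy-3,4-bis{[(4-methoxybenzyl)oxy]methyl}-2-methylpent-4-en-1-yl]-3-[(trimethylsilyl)methyl]furan-2(5H)-one, via trimethylsilyl ether 26 (not isolated)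
Conditions: (R,R)-(salen)CrSbF6 (5 mol%), 4 Å MS, CH2Cl2, −20 °C; then 1 M HCl, THF, 0 °C
Reagents that add atoms: none
Why: Catalyst-controlled vinylogous Mukaiyama aldol at the γ-carbon of the silyloxyfuran on the Re face of the aldehyde with anti (erythro) simple selectivity forms the C8–C9 bond and sets C8 (R) and C9 (S).

Step 18
Reactants: 27 (5R)-5-[(1S,2S,3S)-2-ethenyl-1-hydroxy-3,4-bis{[(4-methoxybenzyl)oxy]methyl}-2-methylpent-4-en-1-yl]-3-[(trimethylsilyl)methyl]furan-2(5H)-one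
Product: 28 (5R)-5-[(1S,2S,3S)-1-hydroxy-3,4-bis{[(4-methoxybenzyl)oxy]methyl}-2-methyl-2-[(2S)-oxiran-2-yl]pent-4-en-1-yl]-3-[(trimethylsilyl)methyl]furan-2(5H)-one
Conditions: VO(acac)2 (5 mol%), t-BuOOH (1.5 equiv), CH2Cl2, 0 → 25 °C
Reagents that add atoms: tert-butyl hydroperoxide CC(C)(C)OO
Why: Hydroxyl-directed vanadium-catalysed epoxidation of the homoallylic vinyl group through a chair-like vanadate transition state, with the bulkier C5 branch of the quaternary centre equatorial and the methyl axial, delivers oxygen to one face and sets the oxirane carbon C1 (S), while the electron-poor butenolide and the more remote 1,1-disubstituted alkene react more slowly.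

Step 19
Reactants: 28 (5R)-5-[(1S,2S,3S)-1-hydroxy-3,4-bis{[(4-methoxybenzyl)oxy]methyl}-2-methyl-2-[(2S)-oxiran-2-yl]pent-4-en-1-yl]-3-[(trimethylsilyl)methyl]furan-2(5H)-one
Product: 29 (1S,2R,3S)-3,4-bis{[(4-methoxybenzyl)oxy]methyl}-2-methyl-2-[(2S)-oxiran-2-yl]-1-{(2R)-5-oxo-4-[(trimethylsilyl)methyl]-2,5-dihydrofuran-2-yl}pent-4-en-1-yl 2-methylprop-2-enoate
Conditions: methacryloyl chloride, pyridine, DMAP (cat.), CH2Cl2, 0 °C
Reagents that add atoms: 2-methylprop-2-enoyl chloride C=C(C)C(Cl)=O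
Why: DMAP-catalysed acylation of the hindered C9 carbinol installs the methacrylate with retention, and the low temperature limits base-induced elimination to a γ-ylidene butenolide.

Step 20
Reactants: 29 (1S,2R,3S)-3,4-bis{[(4-methoxybenzyl)oxy]methyl}-2-methyl-2-[(2S)-oxiran-2-yl]-1-{(2R)-5-oxo-4-[(trimethylsilyl)methyl]-2,5-dihydrofuran-2-yl}pent-4-en-1-yl 2-methylprop-2-enoate
Product: 30 (1S,2R,3S)-3,4-bis(hydroxymethyl)-2-methyl-2-[(2S)-oxiran-2-yl]-1-{(2R)-5-oxo-4-[(trimethylsilyl)methyl]-2,5-dihydrofuran-2-yl}pent-4-en-1-yl 2-methylprop-2-enoate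
Conditions: DDQ (2.5 equiv), CH2Cl2/pH 7 phosphate buffer, 0 °C
Reagents that add atoms: none
Why: Oxidative cleavage of both PMB ethers by DDQ under buffered neutral conditions spares the oxirane, the allylsilane and both esters.

Step 21
Reactants: 30 (1S,2R,3S)-3,4-bis(hydroxymethyl)-2-methyl-2-[(2S)-oxiran-2-yl]-1-{(2R)-5-oxo-4-[(trimethylsilyl)methyl]-2,5-dihydrofuran-2-yl}pent-4-en-1-yl 2-methylprop-2-enoate
Product: 31 (1S,2R,3R)-3,4-diformyl-2-methyl-2-[(2S)-oxiran-2-yl]-1-{(2R)-5-oxo-4-[(trimethylsilyl)methyl]-2,5-dihydrofuran-2-yl}pent-4-en-1-yl 2-methylprop-2-enoate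
Conditions: Dess–Martin periodinane (2.5 equiv), NaHCO3, CH2Cl2, 0 °C; used at once
Reagents that add atoms: none
Why: Buffered Dess–Martin oxidation of both primary alcohols gives the C6 aldehyde and the C15 enal without epimerising C5 or moving the 1,1-disubstituted double bond.

Step 22
Reactants: 31 (1S,2R,3R)-3,4-diformyl-2-methyl-2-[(2S)-oxiran-2-yl]-1-{(2R)-5-oxo-4-[(trimethylsilyl)methyl]-2,5-dihydrofuran-2-yl}pent-4-en-1-yl 2-methylprop-2-enoate
Product: 32 (3aR,4S,5R,6R,7S,7aR)-4-hydroxy-6-methyl-3-methylidene-6-[(2S)-oxiran-2-yl]-2-oxo-5-(3-oxoprop-1-en-2-yl)octahydro-1-benzofuran-7-yl 2-methylprop-2-enoate (CNP0124638.3)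
Conditions: BF3·OEt2 (1.2 equiv), CH2Cl2, −78 °C, 20 min; aqueous NaHCO3 quench at −78 °C
Reagents that add atoms: none
Why: Intramolecular Hosomi–Sakurai allylation in which the γ-carbon C7 of the 2-carbonyl allylsilane attacks the BF3-activated saturated C6 aldehyde (six-membered closure, faster than seven-membered attack on the enal) in a chair-like transition state, the tether through C8 forcing cis ring fusion at C7 and the equatorial carbonyl oxygen giving the C6 hydroxyl trans to C11, while loss of silicon creates the exo-methylene lactone.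

**Compound list**
1 | 2-methylidenepropane-1,3-diol | C=C(CO)CO | starting material
2 | 2-(hydroxymethyl)prop-2-en-1-yl 2,2-dimethylpropanoate | C=C(CO)COC(=O)C(C)(C)C | intermediate
3 | 2-(bromomethyl)prop-2-en-1-yl 2,2-dimethylpropanoate | C=C(CBr)COC(=O)C(C)(C)C | intermediate
4 | {2-[(2,2-dimethylpropanoyloxy)methyl]prop-2-en-1-yl}zinc bromide | C=C(C[Zn]Br)COC(=O)C(C)(C)C | intermediate
5 | 3-{[(2,2-dimethylpropanoyl)oxy]methyl}but-3-enoic acid | C=C(CC(=O)O)COC(=O)C(C)(C)C | intermediate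
6 | but-2-yne-1,4-diol | OCC#CCO | starting material
7 | 4-[(triethylsilyl)oxy]but-2-yn-1-ol | OCC#CCO[Si](CC)(CC)CC | intermediate
8 | sodium cyclic alkenylalanate (five-membered O–Al–C ring, two 2-methoxyethoxy ligands on aluminium) | [Na+].COCCO[Al-]1(OCCOC)OCC=C1CO[Si](CC)(CC)CC | intermediate
9 | (2Z)-3-iodo-4-[(triethylsilyl)oxy]but-2-en-1-ol | OC/C=C(\I)CO[Si](CC)(CC)CC | intermediate
10 | (2E)-3-methyl-4-[(triethylsilyl)oxy]but-2-en-1-ol | OC/C=C(\C)CO[Si](CC)(CC)CC | intermediate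
11 | furan-2-carbaldehyde (furfural) | O=Cc1ccco1 | starting material
12 | furan-2-yl formate | O=COc1ccco1 | intermediate
13 | furan-2(3H)-one | O=C1CC=CO1 | intermediate
14 | furan-2(5H)-one | O=C1C=CCO1 | intermediate
15 | trans-3,4-dibromodihydrofuran-2(3H)-one (racemate, one enantiomer drawn) | O=C1OC[C@H](Br)[C@H]1Br | intermediate
16 | 3-bromofuran-2(5H)-one | O=C1OCC=C1Br | intermediate
17 | 3-[(trimethylsilyl)methyl]furan-2(5H)-one | O=C1OCC=C1C[Si](C)(C)C | intermediate
18 | trimethyl({3-[(trimethylsilyl)methyl]furan-2-yl}oxy)silane | C[Si](C)(C)Cc1ccoc1O[Si](C)(C)C | intermediate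
19 | (2E)-3-methyl-4-[(triethylsilyl)oxy]but-2-en-1-yl 3-{[(2,2-dimethylpropanoyl)oxy]methyl}but-3-enoate | C=C(CC(=O)OC/C=C(\C)CO[Si](CC)(CC)CC)COC(=O)C(C)(C)C | intermediate
20 | E(O) boron ketene acetal of 19 bound to the (4R,5R)-diazaborolidine | C=C(COC(=O)C(C)(C)C)/C=C(/OB1N(S(=O)(=O)c2cc(cc(c2)C(F)(F)F)C(F)(F)F)[C@H](c2ccccc2)[C@@H](c2ccccc2)N1S(=O)(=O)c1cc(cc(c1)C(F)(F)F)C(F)(F)F)OC/C=C(\C)CO[Si](CC)(CC)CC | intermediate
21 | (2S,3S)-2-{3-[(2,2-dimethylpropanoyl)oxy]prop-1-en-2-yl}-3-methyl-3-{[(triethylsilyl)oxy]methyl}pent-4-enoic acid | OC(=O)[C@@H](C(=C)COC(=O)C(C)(C)C)[C@](C)(C=C)CO[Si](CC)(CC)CC | intermediate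
22 | (2S,3S)-2-(3-hydroxyprop-1-en-2-yl)-3-methyl-3-{[(triethylsilyl)oxy]methyl}pent-4-en-1-ol | OC[C@@H](C(=C)CO)[C@](C)(C=C)CO[Si](CC)(CC)CC | intermediate
23 | triethyl{[(2S,3S)-2-ethenyl-3,4-bis{[(4-methoxybenzyl)oxy]methyl}-2-methylpent-4-en-1-yl]oxy}silane | COc1ccc(COC[C@@H](C(=C)COCc2ccc(OC)cc2)[C@](C)(C=C)CO[Si](CC)(CC)CC)cc1 | intermediate
24 | (2S,3S)-2-ethenyl-3,4-bis{[(4-methoxybenzyl)oxy]methyl}-2-methylpent-4-en-1-ol | COc1ccc(COC[C@@H](C(=C)COCc2ccc(OC)cc2)[C@](C)(C=C)CO)cc1 | intermediate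
25 | (2S,3S)-2-ethenyl-3,4-bis{[(4-methoxybenzyl)oxy]methyl}-2-methylpent-4-enal | O=C[C@@](C)(C=C)[C@@H](COCc1ccc(OC)cc1)C(=C)COCc1ccc(OC)cc1 | intermediate
26 | (5R)-5-[(1S,2S,3S)-2-ethenyl-3,4-bis{[(4-methoxybenzyl)oxy]methyl}-2-methyl-1-[(trimethylsilyl)oxy]pent-4-en-1-yl]-3-[(trimethylsilyl)methyl]furan-2(5H)-one | O=C1O[C@@H]([C@@H](O[Si](C)(C)C)[C@@](C)(C=C)[C@@H](COCc2ccc(OC)cc2)C(=C)COCc2ccc(OC)cc2)C=C1C[Si](C)(C)C | intermediate
27 | (5R)-5-[(1S,2S,3S)-2-ethenyl-1-hydroxy-3,4-bis{[(4-methoxybenzyl)oxy]methyl}-2-methylpent-4-en-1-yl]-3-[(trimethylsilyl)methyl]furan-2(5H)-one | O=C1O[C@@H]([C@@H](O)[C@@](C)(C=C)[C@@H](COCc2ccc(OC)cc2)C(=C)COCc2ccc(OC)cc2)C=C1C[Si](C)(C)C | intermediate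
28 | (5R)-5-[(1S,2S,3S)-1-hydroxy-3,4-bis{[(4-methoxybenzyl)oxy]methyl}-2-methyl-2-[(2S)-oxiran-2-yl]pent-4-en-1-yl]-3-[(trimethylsilyl)methyl]furan-2(5H)-one | O=C1O[C@@H]([C@@H](O)[C@@](C)([C@H]2CO2)[C@@H](COCc2ccc(OC)cc2)C(=C)COCc2ccc(OC)cc2)C=C1C[Si](C)(C)C | intermediate
29 | (1S,2R,3S)-3,4-bis{[(4-methoxybenzyl)oxy]methyl}-2-methyl-2-[(2S)-oxiran-2-yl]-1-{(2R)-5-oxo-4-[(trimethylsilyl)methyl]-2,5-dihydrofuran-2-yl}pent-4-en-1-yl 2-methylprop-2-enoate | O=C1O[C@@H]([C@@H](OC(=O)C(C)=C)[C@@](C)([C@H]2CO2)[C@@H](COCc2ccc(OC)cc2)C(=C)COCc2ccc(OC)cc2)C=C1C[Si](C)(C)C | intermediate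
30 | (1S,2R,3S)-3,4-bis(hydroxymethyl)-2-methyl-2-[(2S)-oxiran-2-yl]-1-{(2R)-5-oxo-4-[(trimethylsilyl)methyl]-2,5-dihydrofuran-2-yl}pent-4-en-1-yl 2-methylprop-2-enoate | O=C1O[C@@H]([C@@H](OC(=O)C(C)=C)[C@@](C)([C@H]2CO2)[C@@H](CO)C(=C)CO)C=C1C[Si](C)(C)C | intermediate
31 | (1S,2R,3R)-3,4-diformyl-2-methyl-2-[(2S)-oxiran-2-yl]-1-{(2R)-5-oxo-4-[(trimethylsilyl)methyl]-2,5-dihydrofuran-2-yl}pent-4-en-1-yl 2-methylprop-2-enoate | O=C1O[C@@H]([C@@H](OC(=O)C(C)=C)[C@@](C)([C@H]2CO2)[C@@H](C=O)C(=C)C=O)C=C1C[Si](C)(C)C | intermediate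
32 | (3aR,4S,5R,6R,7S,7aR)-4-hydroxy-6-methyl-3-methylidene-6-[(2S)-oxiran-2-yl]-2-oxo-5-(3-oxoprop-1-en-2-yl)octahydro-1-benzofuran-7-yl 2-methylprop-2-enoate | C=C(C)C(=O)O[C@@H]1[C@@H]2OC(=O)C(=C)[C@@H]2[C@@H](O)[C@@H](C(=C)C=O)[C@]1(C)[C@H]1CO1 | target

**Step count**
Total: 22 steps. Longest linear sequence: 14 steps (steps 1–3 or 4–6, then 12–22); 14/22 = 0.64.

**Three steps most likely to fail**

Step 17. The aldehyde is α-quaternary and hindered, and catalyst control of both the face and the anti selectivity is unproven on such a substrate. The fallback sets out from 25 and comes back at 27, and replaces the aldol by a furan-based, reagent-controlled sequence. 3-Bromofuran is coupled with Me3SiCH2MgCl (NiCl2(dppp)) to give 3-[(trimethylsilyl)methyl]furan F1. Lithiation at the less hindered α-position (n-BuLi) and addition to 25 give the furyl carbinol mixture F2. Dess–Martin oxidation gives the furyl ketone F3. Oxazaborolidine-catalysed (CBS) borane reduction then sets C9 and gives the (1S)-furyl carbinol F4. Singlet oxygen (O2, rose bengal, hν, iPr2NEt, −78 °C) oxidises the furan regioselectively to the γ-hydroxybutenolide F5. NaBH4/CeCl3 reduces its open keto-acid form under 1,2-chelation control (anti), and lactonisation returns 27.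

Step 18. The 1,1-disubstituted alkene is bishomoallylic to the same hydroxyl and may compete, and face selectivity in the flexible secondary carbinol rests on the chair model alone. The fallback sets out from 23 and comes back at 28, and epoxidises before the aldol, where only the quaternary centre biases the vanadate chair. PPTS in MeOH removes the triethylsilyl group to give the primary alcohol 24, isolated this time. VO(acac)2/t-BuOOH gives the epoxy alcohol F6. Dess–Martin oxidation gives the epoxy aldehyde F7. The aldol of step 17 on F7 gives the trimethylsilyl ether F8 and, after mild acid, 28.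

Step 22. BF3 may open or rearrange the oxirane, and the C6 configuration depends on which chair the closure prefers. The fallback sets out from 31 and comes back at 32, and changes the ring closure to a metal-mediated Barbier allylation under neutral conditions. N-Bromosuccinimide bromodesilylates the allylsilane with allylic transposition to the 4-bromo-3-methylidene lactone F9 (C7 epimers). Indium powder (In) in THF/H2O then forms the allylindium, which adds to the C6 aldehyde through a chair transition state to give 32.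

**Further compounds**
F1 | step 17 | 3-[(trimethylsilyl)methyl]furan | C[Si](C)(C)Cc1ccoc1
F2 | step 17 | (2S,3S)-2-ethenyl-3,4-bis{[(4-methoxybenzyl)oxy]methyl}-2-methyl-1-{4-[(trimethylsilyl)methyl]furan-2-yl}pent-4-en-1-ol (both C1 epimers) | OC(c1cc(C[Si](C)(C)C)co1)[C@@](C)(C=C)[C@@H](COCc1ccc(OC)cc1)C(=C)COCc1ccc(OC)cc1
F3 | step 17 | (2S,3S)-2-ethenyl-3,4-bis{[(4-methoxybenzyl)oxy]methyl}-2-methyl-1-{4-[(trimethylsilyl)methyl]furan-2-yl}pent-4-en-1-one | O=C(c1cc(C[Si](C)(C)C)co1)[C@@](C)(C=C)[C@@H](COCc1ccc(OC)cc1)C(=C)COCc1ccc(OC)cc1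
F4 | step 17 | (1S,2S,3S)-2-ethenyl-3,4-bis{[(4-methoxybenzyl)oxy]methyl}-2-methyl-1-{4-[(trimethylsilyl)methyl]furan-2-yl}pent-4-en-1-ol | O[C@H](c1cc(C[Si](C)(C)C)co1)[C@@](C)(C=C)[C@@H](COCc1ccc(OC)cc1)C(=C)COCc1ccc(OC)cc1
F5 | step 17 | 5-[(1S,2S,3S)-2-ethenyl-1-hydroxy-3,4-bis{[(4-methoxybenzyl)oxy]methyl}-2-methylpent-4-en-1-yl]-5-hydroxy-3-[(trimethylsilyl)methyl]furan-2(5H)-one (hemiketal epimers) | O=C1OC(O)([C@@H](O)[C@@](C)(C=C)[C@@H](COCc2ccc(OC)cc2)C(=C)COCc2ccc(OC)cc2)C=C1C[Si](C)(C)C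
F6 | step 18 | (2S,3S)-3,4-bis{[(4-methoxybenzyl)oxy]methyl}-2-methyl-2-[(2S)-oxiran-2-yl]pent-4-en-1-ol | COc1ccc(COC[C@@H](C(=C)COCc2ccc(OC)cc2)[C@](C)([C@H]2CO2)CO)cc1
F7 | step 18 | (2R,3S)-3,4-bis{[(4-methoxybenzyl)oxy]methyl}-2-methyl-2-[(2S)-oxiran-2-yl]pent-4-enal | O=C[C@@](C)([C@H]1CO1)[C@@H](COCc1ccc(OC)cc1)C(=C)COCc1ccc(OC)cc1
F8 | step 18 | trimethylsilyl ether of 28 at the C1 hydroxyl of the side chain | O=C1O[C@@H]([C@@H](O[Si](C)(C)C)[C@@](C)([C@H]2CO2)[C@@H](COCc2ccc(OC)cc2)C(=C)COCc2ccc(OC)cc2)C=C1C[Si](C)(C)C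
F9 | step 22 | (1S,2R,3R)-1-[(2S)-3-bromo-4-methylidene-5-oxooxolan-2-yl]-3,4-diformyl-2-methyl-2-[(2S)-oxiran-2-yl]pent-4-en-1-yl 2-methylprop-2-enoate (epimers at the bromine-bearing carbon) | C=C1C(Br)[C@H]([C@@H](OC(=O)C(C)=C)[C@@](C)([C@H]2CO2)[C@@H](C=O)C(=C)C=O)OC1=O
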